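The route rests on disconnecting the C4–C5 bond of the benzoquinone ring. In that ring the aryloxy carbon C2 and the alkyl carbon C3 are adjacent, and C5 and C6 are unsubstituted CH. This is the signature of a squarate-derived 2-alkyl-3-aryloxy-4-hydroxy-4-vinylcyclobut-2-enone. On heating, the four-membered ring opens to a dienylketene that closes the C4–C5 bond and aromatises. One operation should therefore turn the cyclobutenone into the fully substituted hydroquinone without touching the 18-membered macrocycle. The precursor is that macrocyclic cyclobutenone. Its two alkene carbons carry the oxygen of arene C and the CH2CH2 arm of arene A, and the ring-B phenol is masked as a triisopropylsilyl ether.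

Key step: step 15

Remark: the target SMILES holds no stereodescriptor and the molecule has no stereocentre (the 18-membered ring is taken as conformationally mobile), so there is only one compound to make; the carbinol centres of 17 and 22 are racemic and vanish.
Labels: arene A = para-phenylene ring; arene B = 1,2,4-trisubstituted (catechol-derived) ring; arene C = meta-phenylene ring; quinone numbering C1(=O), C2(OAr), C3(CH2), C4(=O), C5-H, C6-H. From step 11 on, "2-arylethyl" stands for CH2CH2–arene A–O–arene B(O-TIPS)–CH2CH2–arene C, whose meta oxygen substituent is named in each case.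

Step 1
Reactants: 1 3,4-dihydroxybenzaldehyde
Product: 2 4-(benzyloxy)-3-hydroxybenzaldehyde
Conditions: BnCl (1.0 equiv), NaHCO3, NaI (cat.), DMF, 40 °C
Reagents that add atoms: benzyl chloride, ClCc1ccccc1
Why: Williamson etherification: the 4-OH, para to the formyl group, is the more acidic one and the only one ionised by hydrogencarbonate, so the 3-OH should stay free for the later arylation, and a benzyl ether (unlike a silyl ether) tolerates the hot carbonate of step 5.

Step 2
Reactants: 2 4-(benzyloxy)-3-hydroxybenzaldehyde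
Product: 3 2-(benzyloxy)-5-ethynylphenol
Conditions: dimethyl (1-diazo-2-oxopropyl)phosphonate, K2CO3, MeOH, rt; adjust to pH 6 on work-up
Reagents that add atoms: dimethyl (1-diazo-2-oxopropyl)phosphonate, COP(=O)(OC)C(=[N+]=[N-])C(C)=O
Why: The Seyferth–Gilbert homologation in its Ohira–Bestmann form turns ArCHO into ArC≡CH, tolerates the meta-phenoxide, and removes the ring-B formyl group before a second aldehyde enters in step 5, so two aldehydes never have to be told apart.

Step 3
Reactants: 4 3-iodophenol
Product: 5 1-iodo-3-(methoxymethoxy)benzene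
Conditions: MOMCl, iPr2NEt, CH2Cl2, 0 °C → rt
Reagents that add atoms: chloromethyl methyl ether, COCCl
Why: Standard acetal (MOM) protection of a phenol; the MOM ether withstands base, borane, hydrogenation and magnesium and is orthogonal to both benzyl and TIPS.

Step 4
Reactants: 3 2-(benzyloxy)-5-ethynylphenol; 5 1-iodo-3-(methoxymethoxy)benzene
Product: 6 2-(benzyloxy)-5-{[3-(methoxymethoxy)phenyl]ethynyl}phenol
Conditions: PdCl2(PPh3)2 (2 mol %), CuI (4 mol %), Et3N, THF, rt, Ar
Reagents that add atoms: none
Why: Sonogashira coupling of an aryl iodide with a terminal arylalkyne proceeds at room temperature and tolerates the free phenol.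

Step 5
Reactants: 6 2-(benzyloxy)-5-{[3-(methoxymethoxy)phenyl]ethynyl}phenol; 7 4-fluorobenzaldehyde
Product: 8 4-[2-(benzyloxy)-5-{[3-(methoxymethoxy)phenyl]ethynyl}phenoxy]benzaldehyde
Conditions: K2CO3, DMF, 120 °C
Reagents that add atoms: none
Why: SNAr (addition–elimination through a Meisenheimer adduct): the para-formyl group activates the C–F bond toward the only free phenoxide, while the alkyne, benzyl ether and MOM ether are inert to K2CO3/DMF.

Step 6
Reactants: 8 4-[2-(benzyloxy)-5-{[3-(methoxymethoxy)phenyl]ethynyl}phenoxy]benzaldehyde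
Product: 9 1-(benzyloxy)-2-(4-ethenylphenoxy)-4-{[3-(methoxymethoxy)phenyl]ethynyl}benzene
Conditions: MePPh3Br, KOtBu, THF, 0 °C → rt
Reagents that add atoms: methyltriphenylphosphonium bromide, C[P+](c1ccccc1)(c1ccccc1)c1ccccc1.[Br-]
Why: Wittig methylenation of a non-enolisable aryl aldehyde with the unstabilised ylide; nothing else in 8 is electrophilic.

Step 7
Reactants: 9 1-(benzyloxy)-2-(4-ethenylphenoxy)-4-{[3-(methoxymethoxy)phenyl]ethynyl}benzene
Product: 11 2-{4-[2-(benzyloxy)-5-{[3-(methoxymethoxy)phenyl]ethynyl}phenoxy]phenyl}ethan-1-ol, via B-(2-arylethyl)-9-borabicyclo[3.3.1]nonane 10 (not isolated)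
Conditions: 9-BBN, THF, 0 °C → rt; then NaOH, 30 % H2O2, 0 °C
Reagents that add atoms: hydrogen peroxide, OO
Why: Hydroboration–oxidation: the bulky 9-BBN places boron on the terminal carbon of the styrene and reacts with a monosubstituted alkene much faster than with the internal diarylalkyne, and alkaline peroxide then replaces boron by hydroxyl.

Step 8
Reactants: 11 2-{4-[2-(benzyloxy)-5-{[3-(methoxymethoxy)phenyl]ethynyl}phenoxy]phenyl}ethan-1-ol
Product: 12 1-(benzyloxy)-2-[4-(2-bromoethyl)phenoxy]-4-{[3-(methoxymethoxy)phenyl]ethynyl}benzene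
Conditions: CBr4, PPh3, CH2Cl2, 0 °C
Reagents that add atoms: tetrabromomethane, BrC(Br)(Br)Br
Why: Appel reaction: SN2 displacement of the alkoxyphosphonium ion by bromide under essentially neutral conditions that spare the acetal, the benzyl ether and the alkyne.

Step 9
Reactants: 12 1-(benzyloxy)-2-[4-(2-bromoethyl)phenoxy]-4-{[3-(methoxymethoxy)phenyl]ethynyl}benzene
Product: 13 2-[4-(2-bromoethyl)phenoxy]-4-{2-[3-(methoxymethoxy)phenyl]ethyl}phenol
Conditions: H2 (1 atm), 10 % Pd/C, EtOAc–EtOH, rt
Reagents that add atoms: none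
Why: Heterogeneous catalytic hydrogenation saturates the alkyne to the CH2CH2 bridge and hydrogenolyses the benzyl aryl ether in the same operation, whereas an unactivated primary alkyl bromide and the MOM ether are not reduced in neutral medium.

Step 10
Reactants: 13 2-[4-(2-bromoethyl)phenoxy]-4-{2-[3-(methoxymethoxy)phenyl]ethyl}phenol
Product: 14 {2-[4-(2-bromoethyl)phenoxy]-4-{2-[3-(methoxymethoxy)phenyl]ethyl}phenoxy}tri(propan-2-yl)silane
Conditions: TIPSCl, imidazole, DMF, rt
Reagents that add atoms: chlorotriisopropylsilane, CC(C)[Si](Cl)(C(C)C)C(C)C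
Why: Imidazole-mediated silylation of the single free phenol; the TIPS group is installed only now because it would not have survived step 5, and silylation is far faster than N-alkylation of imidazole by the primary bromide.

Step 11
Reactants: 14 {2-[4-(2-bromoethyl)phenoxy]-4-{2-[3-(methoxymethoxy)phenyl]ethyl}phenoxy}tri(propan-2-yl)silane; 15 diisopropyl squarate
Product: 18 3-(2-arylethyl)-4-isopropoxycyclobut-3-ene-1,2-dione (arene-C O-MOM), via 2-arylethylmagnesium bromide 16 (not isolated), via (±)-4-(2-arylethyl)-4-hydroxy-2,3-diisopropoxycyclobut-2-en-1-one 17 (not isolated)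
Conditions: Mg, I2 (cat.), THF, 40 °C; add to 15 (1.2 equiv), THF, −78 °C; 2 M HCl quench; conc. HCl (cat.), CH2Cl2, rt
Reagents that add atoms: none
Why: Grignard formation from a primary 2-arylethyl bromide, 1,2-addition to one squarate carbonyl at −78 °C and acid-catalysed allylic transposition with loss of isopropanol is the standard entry to 3-alkyl-4-alkoxycyclobutenediones; the centre of 17 is racemic and disappears, and any MOM loss here is harmless because step 12 removes that group.

Step 12
Reactants: 18 3-(2-arylethyl)-4-isopropoxycyclobut-3-ene-1,2-dione (arene-C O-MOM)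
Product: 19 seco acid, 3-(2-arylethyl)-4-hydroxycyclobut-3-ene-1,2-dione (arene-C OH free; ring-B O-TIPS)
Conditions: 3 M aq HCl–THF (1:1), 45 °C
Reagents that add atoms: water, O
Why: Acid-catalysed addition–elimination hydrolysis of the vinylogous ester and acetal hydrolysis of the MOM group occur together, while the aryl TIPS ether, shielded by the ortho aryloxy group, belongs to the most acid-stable silyl ethers.

Step 13
Reactants: 19 seco acid
Product: 21 macrocyclic 3-alkyl-4-aryloxycyclobut-3-ene-1,2-dione (ring-B O-TIPS), via seco 3-chlorocyclobut-3-ene-1,2-dione 20 (not isolated)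
Conditions: (COCl)2 (1.05 equiv), DMF (cat.), CH2Cl2, 0 °C → rt, evaporate; then syringe-pump addition (12 h) to iPr2NEt (3 equiv), CH2Cl2, rt, final 1 mM
Reagents that add atoms: none
Why: Vilsmeier-type activation converts the strongly acidic vinylogous acid into the vinylogous acid chloride 20 much faster than a neutral phenol is acylated without base (as when hydroxybenzoic acids are turned into their acid chlorides), and under pseudo-high dilution the base then lets the arene-C phenol, the only unsilylated one, displace chloride by addition–elimination through oxygen (a vinylogous macrolactonisation), closing the 18-membered ring in which cyclobutene C3 holds the CH2CH2 of arene A while C4 holds the oxygen of arene C.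

Step 14
Reactants: 21 macrocyclic 3-alkyl-4-aryloxycyclobut-3-ene-1,2-dione
Product: 22 (±)-macrocyclic 2-alkyl-3-aryloxy-4-hydroxy-4-vinylcyclobut-2-en-1-one (ring-B O-TIPS)
Conditions: CH2=CHMgBr (1.3 equiv), THF, −78 °C; sat. aq NH4Cl at −78 °C
Reagents that add atoms: vinylmagnesium bromide, C=C[Mg]Br
Why: 1,2-Addition of a vinyl Grignard reagent to a cyclobutenedione: the carbonyl next to the aryloxy-bearing carbon lies outside the vinylogous ester and is the more electrophilic, the new carbinol centre forms as a racemate and is erased in step 15, and addition to the other carbonyl would lead to the same hydroquinone because the vinyl group is unsubstituted.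

Step 15
Reactants: 22 (±)-macrocyclic 2-alkyl-3-aryloxy-4-hydroxy-4-vinylcyclobut-2-en-1-one
Product: 25 macrocyclic 2-aryloxy-3-alkylbenzene-1,4-diol (ring-B O-TIPS), via (Z)-dienylketene 23 (not isolated), via 4-hydroxycyclohexa-2,4-dien-1-one tautomer 24 (not isolated)
Conditions: degassed toluene (5 mM), 110 °C, Ar
Reagents that add atoms: none
Why: Heat drives a four-electron conrotatory opening of the C1–C4 bond of the strained cyclobutenone to the dienylketene 23, whose ketene carbon (future quinone C4) bonds to the vinyl terminus (future C5) in a six-electron disrotatory electrocyclisation to give 24, and enolisation aromatises this to 25. The closest known reaction type is the Moore rearrangement of squarate-derived 4-alkenyl-4-hydroxycyclobutenones to hydroquinones. The only ring closed is the six-membered carbocycle, by a 6π electrocyclisation; the 18-membered ring is neither made nor broken because it is anchored on the two cyclobutene alkene carbons, which end up as C2 and C3. No stereocentre is created and the racemic carbinol centre of 22 is destroyed. The step needs torquoselectivity: the donor hydroxyl on C4 rotates outward, which places the vinyl group next to the ketene, and both C4 substituents lie outside the macrocycle, so the tether cannot oppose this. Dilution and exclusion of nucleophiles and oxygen should let cyclisation beat ketene trapping.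

Step 16
Reactants: 25 macrocyclic 2-aryloxy-3-alkylbenzene-1,4-diol
Product: 26 O-triisopropylsilyl marchantinquinone
Conditions: Ag2O (2 equiv), CH2Cl2, rt, dark
Reagents that add atoms: none
Why: Two-electron oxidation of a hydroquinone by silver(I) oxide under neutral, non-nucleophilic conditions that leave the silyl ether, the diaryl ethers and the benzylic positions alone.

Step 17
Reactants: 26 O-triisopropylsilyl marchantinquinone
Product: 27 marchantinquinone
Conditions: HF·pyridine, THF, 0 °C → rt (PTFE vessel)
Reagents that add atoms: none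
Why: Fluoride-mediated Si–O cleavage driven by the strong Si–F bond; the acidic, weakly nucleophilic HF·pyridine avoids the basic conditions under which an aryloxyquinone would suffer addition–elimination.

Compound list
1 | 3,4-dihydroxybenzaldehyde | O=Cc1ccc(O)c(O)c1 | starting material
2 | 4-(benzyloxy)-3-hydroxybenzaldehyde | O=Cc1ccc(OCc2ccccc2)c(O)c1 | intermediate
3 | 2-(benzyloxy)-5-ethynylphenol | C#Cc1ccc(OCc2ccccc2)c(O)c1 | intermediate
4 | 3-iodophenol | Oc1cccc(I)c1 | starting material
5 | 1-iodo-3-(methoxymethoxy)benzene | COCOc1cccc(I)c1 | intermediate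
6 | 2-(benzyloxy)-5-{[3-(methoxymethoxy)phenyl]ethynyl}phenol | COCOc1cccc(c1)C#Cc1ccc(OCc2ccccc2)c(O)c1 | intermediate
7 | 4-fluorobenzaldehyde | O=Cc1ccc(F)cc1 | starting material
8 | 4-[2-(benzyloxy)-5-{[3-(methoxymethoxy)phenyl]ethynyl}phenoxy]benzaldehyde | COCOc1cccc(c1)C#Cc1ccc(OCc2ccccc2)c(Oc2ccc(C=O)cc2)c1 | intermediate
9 | 1-(benzyloxy)-2-(4-ethenylphenoxy)-4-{[3-(methoxymethoxy)phenyl]ethynyl}benzene | COCOc1cccc(c1)C#Cc1ccc(OCc2ccccc2)c(Oc2ccc(C=C)cc2)c1 | intermediate
10 | B-(2-arylethyl)-9-borabicyclo[3.3.1]nonane from 9 | COCOc1cccc(c1)C#Cc1ccc(OCc2ccccc2)c(Oc2ccc(CCB3C4CCCC3CCC4)cc2)c1 | intermediate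
11 | 2-{4-[2-(benzyloxy)-5-{[3-(methoxymethoxy)phenyl]ethynyl}phenoxy]phenyl}ethan-1-ol | COCOc1cccc(c1)C#Cc1ccc(OCc2ccccc2)c(Oc2ccc(CCO)cc2)c1 | intermediate
12 | 1-(benzyloxy)-2-[4-(2-bromoethyl)phenoxy]-4-{[3-(methoxymethoxy)phenyl]ethynyl}benzene | COCOc1cccc(c1)C#Cc1ccc(OCc2ccccc2)c(Oc2ccc(CCBr)cc2)c1 | intermediate
13 | 2-[4-(2-bromoethyl)phenoxy]-4-{2-[3-(methoxymethoxy)phenyl]ethyl}phenol | COCOc1cccc(c1)CCc1ccc(O)c(Oc2ccc(CCBr)cc2)c1 | intermediate
14 | {2-[4-(2-bromoethyl)phenoxy]-4-{2-[3-(methoxymethoxy)phenyl]ethyl}phenoxy}tri(propan-2-yl)silane | COCOc1cccc(c1)CCc1ccc(O[Si](C(C)C)(C(C)C)C(C)C)c(Oc2ccc(CCBr)cc2)c1 | intermediate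
15 | diisopropyl squarate | CC(C)OC1=C(OC(C)C)C(=O)C1=O | starting material
16 | 2-arylethylmagnesium bromide from 14 | COCOc1cccc(c1)CCc1ccc(O[Si](C(C)C)(C(C)C)C(C)C)c(Oc2ccc(CC[Mg]Br)cc2)c1 | intermediate
17 | (±)-4-(2-arylethyl)-4-hydroxy-2,3-diisopropoxycyclobut-2-en-1-one | CC(C)OC1=C(OC(C)C)C(O)(CCc2ccc(Oc3cc(CCc4cccc(OCOC)c4)ccc3O[Si](C(C)C)(C(C)C)C(C)C)cc2)C1=O | intermediate
18 | 3-(2-arylethyl)-4-isopropoxycyclobut-3-ene-1,2-dione (arene-C O-MOM) | CC(C)OC1=C(CCc2ccc(Oc3cc(CCc4cccc(OCOC)c4)ccc3O[Si](C(C)C)(C(C)C)C(C)C)cc2)C(=O)C1=O | intermediate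
19 | seco acid, 3-(2-arylethyl)-4-hydroxycyclobut-3-ene-1,2-dione (arene-C OH free; ring-B O-TIPS) | OC1=C(CCc2ccc(Oc3cc(CCc4cccc(O)c4)ccc3O[Si](C(C)C)(C(C)C)C(C)C)cc2)C(=O)C1=O | intermediate
20 | seco 3-chlorocyclobut-3-ene-1,2-dione, 3-chloro-4-(2-arylethyl)cyclobut-3-ene-1,2-dione (arene-C OH free; ring-B O-TIPS) | ClC1=C(CCc2ccc(Oc3cc(CCc4cccc(O)c4)ccc3O[Si](C(C)C)(C(C)C)C(C)C)cc2)C(=O)C1=O | intermediate
21 | macrocyclic 3-alkyl-4-aryloxycyclobut-3-ene-1,2-dione (18-membered ring; ring-B O-TIPS) | O=C1C(=O)C2=C1Oc1cccc(c1)CCc1ccc(O[Si](C(C)C)(C(C)C)C(C)C)c(c1)Oc1ccc(CC2)cc1 | intermediate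
22 | (±)-macrocyclic 2-alkyl-3-aryloxy-4-hydroxy-4-vinylcyclobut-2-en-1-one (O-TIPS) | C=CC1(O)C(=O)C2=C1Oc1cccc(c1)CCc1ccc(O[Si](C(C)C)(C(C)C)C(C)C)c(c1)Oc1ccc(CC2)cc1 | intermediate
23 | macrocyclic (Z)-dienylketene (vinyl cis to the ketene-bearing carbon) | C=C/C(O)=C1/Oc2cccc(c2)CCc2ccc(O[Si](C(C)C)(C(C)C)C(C)C)c(c2)Oc2ccc(CCC1=C=O)cc2 | intermediate
24 | macrocyclic 4-hydroxycyclohexa-2,4-dien-1-one tautomer | O=C1CC=C(O)C2=C1CCc1ccc(cc1)Oc1cc(ccc1O[Si](C(C)C)(C(C)C)C(C)C)CCc1cccc(c1)O2 | intermediate
25 | macrocyclic 2-aryloxy-3-alkylbenzene-1,4-diol (O-TIPS) | Oc1ccc(O)c2c1CCc1ccc(cc1)Oc1cc(ccc1O[Si](C(C)C)(C(C)C)C(C)C)CCc1cccc(c1)O2 | intermediate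
26 | O-triisopropylsilyl marchantinquinone | O=C1C=CC(=O)C2=C1CCc1ccc(cc1)Oc1cc(ccc1O[Si](C(C)C)(C(C)C)C(C)C)CCc1cccc(c1)O2 | intermediate
27 | marchantinquinone | O=C1C=CC(=O)C2=C1CCc1ccc(cc1)Oc1cc(ccc1O)CCc1cccc(c1)O2 | target

Total step count: 17. Longest linear sequence: 16 (steps 1, 2, 4–17; step 3 is a one-step branch).

Steps most likely to fail

Step 15. The dienylketene may be intercepted by a hydroxyl group of the same or another molecule. The hydroxyl may also rotate inward. In either case, lactone or ester formation would compete with the electrocyclisation. The fallback sets out from 22. Its tertiary hydroxyl is capped (TMSOTf, 2,6-lutidine, CH2Cl2, −78 °C) to give the macrocyclic 4-(trimethylsilyloxy)-4-vinylcyclobutenone F1. This ether has no free OH to trap a ketene, and the silyloxy group is still an outward-rotating donor. Thermolysis in toluene should then give the mono-O-trimethylsilyl hydroquinone F2. Brief methanolysis (citric acid, MeOH, rt) comes back to the route at 25.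

Step 13. Oligomerisation may outrun ring closure, or the free phenol may be consumed by the chlorinating agent before the base is added. The fallback sets out from 19. Both acidic hydroxyls are silylated (TBSCl, imidazole, CH2Cl2, non-aqueous work-up) to give the bis(tert-butyldimethylsilyl) derivative F3. Oxalyl chloride with catalytic DMF then converts the silyl semisquarate directly into the chloride under neutral conditions, giving the phenol-masked chlorocyclobutenedione F4. F4 is added slowly to CsF in MeCN. This should unmask only the unhindered arene-C aryl TBS ether, because the hindered aryl TIPS ether reacts far more slowly. The phenoxide is then present only in trace concentration and should close the ring, which comes back to the route at 21.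

Step 14. Conjugate addition–elimination with loss of the aryloxide (opening of the macrocycle), or enolisation at the CH2 next to the four-membered ring, may compete with 1,2-addition. The fallback sets out from 21. The much less basic ethynylmagnesium bromide (THF, −78 °C) should add strictly 1,2 and give the macrocyclic 4-ethynyl-4-hydroxycyclobutenone F5. Semi-hydrogenation (H2, Lindlar catalyst, quinoline, EtOAc, rt) runs well below the temperature at which 4-alkynylcyclobutenones rearrange. It comes back to the route at 22.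

Further compounds
F1 | step 15 | (±)-macrocyclic 2-alkyl-3-aryloxy-4-(trimethylsilyloxy)-4-vinylcyclobut-2-en-1-one (O-TIPS) | C=CC1(O[Si](C)(C)C)C(=O)C2=C1Oc1cccc(c1)CCc1ccc(O[Si](C(C)C)(C(C)C)C(C)C)c(c1)Oc1ccc(CC2)cc1
F2 | step 15 | macrocyclic hydroquinone, C1-O-trimethylsilyl ether (O-TIPS) | Oc1ccc(O[Si](C)(C)C)c2c1CCc1ccc(cc1)Oc1cc(ccc1O[Si](C(C)C)(C(C)C)C(C)C)CCc1cccc(c1)O2
F3 | step 13 | bis(tert-butyldimethylsilyl) derivative of seco acid 19 | CC(C)(C)[Si](C)(C)OC1=C(CCc2ccc(Oc3cc(CCc4cccc(O[Si](C)(C)C(C)(C)C)c4)ccc3O[Si](C(C)C)(C(C)C)C(C)C)cc2)C(=O)C1=O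
F4 | step 13 | 3-chloro-4-(2-arylethyl)cyclobut-3-ene-1,2-dione with arene-C O-TBS | ClC1=C(CCc2ccc(Oc3cc(CCc4cccc(O[Si](C)(C)C(C)(C)C)c4)ccc3O[Si](C(C)C)(C(C)C)C(C)C)cc2)C(=O)C1=O
F5 | step 14 | (±)-macrocyclic 2-alkyl-3-aryloxy-4-ethynyl-4-hydroxycyclobut-2-en-1-one (O-TIPS) | C#CC1(O)C(=O)C2=C1Oc1cccc(c1)CCc1ccc(O[Si](C(C)C)(C(C)C)C(C)C)c(c1)Oc1ccc(CC2)cc1
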